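**Plan**

1. Retrosynthesis: cut N–C1 and N–C9 (nitrogen inserted last between two primary alcohols); then C4–C12, by reversing a 1,2-shift, to a C5-alkynyl cyclobutanol; then C4–C5 (acetylide + cyclobutanone); then C5–C12 and C6–C7 (enone–allene [2+2]); then C11–C12 (sp2–sp3 coupling on a 2-iodoenone).
2. Enabling feature: in the five-membered ring C4–C5–C6–C7–C12 the C5 ketone lies between C6 and the alkylidene carbon C4, which is bonded to quaternary C12. Such an (E)-2-alkylidenecyclopentanone is the product of a 1,2-shift of ring carbon C12 from C5 onto the inner carbon of a C5-bound alkyne in a four-membered ring C5–C6–C7–C12. That cyclobutane is the head-to-head allene photoadduct of the C13 enone.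
3. Forward ring order: six-membered ring (from 3-methylcyclohexenone) → four-membered ring (photocycloaddition) → five-membered ring (strain-driven ring expansion) → nine-membered ring (double Mitsunobu annulation with the nitrogen atom).
4. Stereochemistry: C15 from copper-catalysed asymmetric β-boration; C7 and C12 from C15-controlled facial selectivity of the [2+2] (cis fusion enforced by the small ring); C13 from thermodynamically controlled ketone reduction; C12 passes through the ring expansion with retention; the E alkene comes from anti migration.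

Key step: step 10

Remark: from the bicyclic stage on, the text uses the biogenetic locants of the target skeleton (N flanked by C1 and C9; chain C1–C2–C3=C4; five-membered ring C4–C5(=O)–C6–C7–C12; six-membered ring C7–C8–C15(CH3 = C16)–C14–C13–C12; chain C12–C11–C10–C9). β is the face of the six-membered ring that carries the fused small ring, and all compounds called starting materials are assumed to be commercial.

**Step 1**
Reactants: 1 3-methylcyclohex-2-en-1-one
Product: 3 (S)-3-hydroxy-3-methylcyclohexan-1-one, via tertiary boronate 2 (not isolated)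
Conditions: [Cu(MeCN)4]PF6 (cat.), QuinoxP* (cat., the antipode that gives (R)-2), LiOt-Bu (cat.), B2pin2, i-PrOH, DMSO, rt; then NaBO3·4H2O, THF/H2O, rt
Reagents that add atoms: sodium perborate, [Na+].[O-]OB=O
Why: Conjugate addition of a boryl complex of monovalent copper with a chiral bisphosphine to a β,β-disubstituted cyclic enone (asymmetric β-boration) should give the tertiary boronate with high enantioselectivity, and perborate oxidation of the C–B bond proceeds with retention, so the ligand sets the future C15 carbinol.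

**Step 2**
Reactants: 3 (S)-3-hydroxy-3-methylcyclohexan-1-one
Product: 5 (S)-5-methyl-5-(trimethylsilyloxy)cyclohex-2-en-1-one, via bis-silyl dienol ether 4 (not isolated)
Conditions: LiN(i-Pr)2 (2.2 equiv), THF, −78 °C; Me3SiCl, −78 to 0 °C; then Pd(OAc)2 (1 equiv), MeCN, rt
Reagents that add atoms: chlorotrimethylsilane, C[Si](C)(C)Cl
Why: The alkoxide directs kinetic enolisation to the remote methylene (the other α-position is flanked by the alkoxide-bearing quaternary carbon), and Saegusa–Ito oxidation of the silyl enol ether by divalent palladium can only dehydrogenate on that side because the carbinol carbon has no hydrogen.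

**Step 3**
Reactants: 5 (S)-5-methyl-5-(trimethylsilyloxy)cyclohex-2-en-1-one
Product: 6 (S)-2-iodo-5-methyl-5-(trimethylsilyloxy)cyclohex-2-en-1-one
Conditions: I2, pyridine/CH2Cl2, 0 °C to rt
Reagents that add atoms: iodine, II
Why: Pyridine-mediated α-iodination of a cyclic enone (conjugate addition of pyridine, iodination of the enolate, elimination; Baylis–Hillman-type) is general and touches no stereocentre.

**Step 4**
Reactants: 6 (S)-2-iodo-5-methyl-5-(trimethylsilyloxy)cyclohex-2-en-1-one; 7 (allyloxy)(tert-butyl)dimethylsilane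
Product: 9 (S)-2-[3-(tert-butyldimethylsilyloxy)propyl]-5-methyl-5-(trimethylsilyloxy)cyclohex-2-en-1-one, via alkylborane 8 (not isolated)
Conditions: 7, 9-BBN-H, THF, rt; then 6, PdCl2(dppf) (cat.), AsPh3 (cat.), Cs2CO3, DMF/THF/H2O, rt
Reagents that add atoms: none
Why: Anti-Markovnikov hydroboration followed by B-alkyl Suzuki–Miyaura coupling with an α-iodoenone is a standard entry to 2-alkylcyclohexenones and attaches C11–C10–C9 to the future C12 at room temperature, mild enough to avoid β-elimination of the silyloxy group.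

**Step 5**
Reactants: 9 (S)-2-[3-(tert-butyldimethylsilyloxy)propyl]-5-methyl-5-(trimethylsilyloxy)cyclohex-2-en-1-one; 10 propa-1,2-diene (allene)
Product: 11 (1S,4S,6R)-1-[3-(tert-butyldimethylsilyloxy)propyl]-4-methyl-8-methylidene-4-(trimethylsilyloxy)bicyclo[4.2.0]octan-2-one (cis-fused; four-membered ring and OSiMe3 β; methyl and side chain α)
Conditions: hν (Hg lamp, Pyrex filter), excess 10, THF, −78 °C
Reagents that add atoms: none
Why: Triplet enone–allene [2+2] photocycloaddition gives the head-to-head adduct (allene central carbon C5 on the enone α-carbon C12) with a necessarily cis ring fusion, and the new C7–C6 bond should form axially on the half-chair that keeps the C16 methyl equatorial, that is syn to the smaller axial C15 silyloxy group, which sets C7 and C12 from C15.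

**Step 6**
Reactants: 11 (1S,4S,6R)-1-[3-(tert-butyldimethylsilyloxy)propyl]-4-methyl-8-methylidene-4-(trimethylsilyloxy)bicyclo[4.2.0]octan-2-one
Product: 13 (1S,2S,4S,6R)-1-[3-(tert-butyldimethylsilyloxy)propyl]-4-methyl-8-methylidenebicyclo[4.2.0]octane-2,4-diol (both hydroxyls β), via trimethylsilyl ether alcohol 12 (not isolated)
Conditions: Li, NH3(l)/THF, t-BuOH, −78 °C; NH4Cl; then K2CO3, MeOH, rt
Reagents that add atoms: none
Why: Dissolving-metal reduction of a ketone passes through a configurationally labile ketyl/carbanion and is thermodynamically controlled, so the equatorial 13β-alcohol (cis to the C15 oxygen) should form because its epimer would be syn-axial to the C16 methyl group; mild methanolysis then removes only the tertiary trimethylsilyl ether.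

**Step 7**
Reactants: 13 (1S,2S,4S,6R)-1-[3-(tert-butyldimethylsilyloxy)propyl]-4-methyl-8-methylidenebicyclo[4.2.0]octane-2,4-diol
Product: 14 (1S,2S,4S,6R)-1-[3-(tert-butyldimethylsilyloxy)propyl]-4-methyl-8-methylidenebicyclo[4.2.0]octane-2,4-diyl diacetate
Conditions: Ac2O (excess), DMAP, Et3N, CH2Cl2, 40 °C
Reagents that add atoms: acetic anhydride, CC(=O)OC(C)=O
Why: DMAP-catalysed acylation with excess anhydride esterifies hindered secondary and tertiary alcohols, installs both acetates of the target in one operation before any nitrogen is present, and masks C13–OH before the cyclobutanone is unveiled.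

**Step 8**
Reactants: 14 (1S,2S,4S,6R)-1-[3-(tert-butyldimethylsilyloxy)propyl]-4-methyl-8-methylidenebicyclo[4.2.0]octane-2,4-diyl diacetate
Product: 15 (1R,2S,4S,6S)-1-[3-(tert-butyldimethylsilyloxy)propyl]-4-methyl-8-oxobicyclo[4.2.0]octane-2,4-diyl diacetate
Conditions: O3, CH2Cl2, −78 °C; then PPh3, −78 °C to rt
Reagents that add atoms: ozone, [O-][O+]=O
Why: Ozonolysis of the 1,1-disubstituted alkene with reductive work-up gives the cyclobutanone, which is stable here because C13 is an acetate and not a ketone, so no retro-Claisen opening of a 1,3-dicarbonyl can occur.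

**Step 9**
Reactants: 15 (1R,2S,4S,6S)-1-[3-(tert-butyldimethylsilyloxy)propyl]-4-methyl-8-oxobicyclo[4.2.0]octane-2,4-diyl diacetate; 16 (but-3-yn-1-yloxy)(tert-butyl)dimethylsilane
Product: 18 (1R,2S,4S,6R,8S)-1-[3-(tert-butyldimethylsilyloxy)propyl]-8-[4-(tert-butyldimethylsilyloxy)but-1-yn-1-yl]-8-hydroxy-4-methylbicyclo[4.2.0]octane-2,4-diyl diacetate, via lithium acetylide 17 (not isolated)
Conditions: 16, n-BuLi, THF, −78 °C; then 15, −78 °C; AcOH quench at −78 °C
Reagents that add atoms: none
Why: A lithium acetylide adds to a strained cyclobutanone at −78 °C much faster than to acetate esters, and a cold acidic quench prevents acetyl transfer to the new alkoxide; attack from the face of the angular chain is expected, but this carbinol centre is destroyed in step 10.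

**Step 10**
Reactants: 18 (1R,2S,4S,6R,8S)-1-[3-(tert-butyldimethylsilyloxy)propyl]-8-[4-(tert-butyldimethylsilyloxy)but-1-yn-1-yl]-8-hydroxy-4-methylbicyclo[4.2.0]octane-2,4-diyl diacetate
Product: 19 (1E,3aS,5S,7S,7aS)-7a-[3-(tert-butyldimethylsilyloxy)propyl]-1-[3-(tert-butyldimethylsilyloxy)propylidene]-5-methyl-2-oxooctahydro-1H-indene-5,7-diyl diacetate
Conditions: (4-CF3C6H4)3PAuCl (5 mol %), AgSbF6 (5 mol %), CH2Cl2, 4 Å MS, rt
Reagents that add atoms: none
Why: Proposed new method: π-coordination of cationic monovalent gold to the C3≡C4 alkyne makes C4 electrophilic, and the strained C5–C12 ring bond, pushed by the hydroxyl lone pair, migrates to C4 anti to gold (semipinacol-type 1,2-shift) to give a vinylgold species that is protodeaurated with retention. The closest known reaction type is the gold-catalysed ring expansion of 1-alkynylcyclopropanols (internal alkynes) and of 1-ethynylcyclobutanols to alkylidenecycloalkanones; the extension is an alkyl-substituted internal alkyne on a cyclobutanol, which should be viable because the strain of the four-membered ring is released, the migrating carbon is quaternary and the carbinol is tertiary. The five-membered ring is closed by enlargement of the four-membered ring (1,2-shift of a ring bond onto the exocyclic alkyne carbon), not by an end-to-end cyclisation. No new stereocentre arises: C12 migrates with retention, so its configuration and the cis C7/C12 fusion are those fixed in step 5, and the E geometry (C12 and C2 cis on C3=C4) follows from the anti relationship of the migrating carbon and gold. The step needs migration of C12 and not C6, which the higher migratory aptitude of the more substituted carbon secures, and a ring expansion faster than Meyer–Schuster rearrangement or hydration, which strain release, a dry non-nucleophilic medium and the absence of any other O–H or N–H nucleophile near the alkyne secure.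

**Step 11**
Reactants: 19 (1E,3aS,5S,7S,7aS)-7a-[3-(tert-butyldimethylsilyloxy)propyl]-1-[3-(tert-butyldimethylsilyloxy)propylidene]-5-methyl-2-oxooctahydro-1H-indene-5,7-diyl diacetate
Product: 20 (1E,3aS,5S,7S,7aS)-7a-(3-hydroxypropyl)-1-(3-hydroxypropylidene)-5-methyl-2-oxooctahydro-1H-indene-5,7-diyl diacetate
Conditions: HF·pyridine, pyridine, THF, 0 °C to rt
Reagents that add atoms: none
Why: Buffered HF·pyridine cleaves primary silyl ethers without touching the acetates or the enone.

**Step 12**
Reactants: 20 (1E,3aS,5S,7S,7aS)-7a-(3-hydroxypropyl)-1-(3-hydroxypropylidene)-5-methyl-2-oxooctahydro-1H-indene-5,7-diyl diacetate; 21 2,4-dinitrobenzenesulfonamide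
Product: 23 N-(2,4-dinitrophenylsulfonyl) azonine (3E,7S,12S,13S,15S)-13β,15β-diacetate 5-ketone (nine-membered ring N–C1–C2–C3=C4–C12–C11–C10–C9 closed on the skeleton of 20), via sulfonamide alcohol 22 (not isolated)
Conditions: 21 (1 equiv), PPh3, DIAD, THF/toluene, high dilution, 0 °C to rt
Reagents that add atoms: none
Why: Fukuyama–Mitsunobu N-alkylation of an acidic arenesulfonamide, first intermolecular (the C9 isomer 22 is drawn; either converges) and then ring-closing by SN2 at a primary carbon, is the established way to close azonane rings of this alkaloid class; here the cis-in-ring C3=C4 bond and quaternary C12 hold the two chains together, and the neutral medium avoids ketone enolate alkylation and vinylogous elimination at C1.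

**Step 13**
Reactants: 23 N-(2,4-dinitrophenylsulfonyl) azonine (3E,7S,12S,13S,15S)-13β,15β-diacetate 5-ketone
Product: 25 CNP0137427.1 (N-formyl azonine (3E,7S,12S,13S,15S)-13β,15β-diacetate 5-ketone), via secondary amine 24 (not isolated)
Conditions: n-PrNH2 (excess), CH2Cl2, rt; concentrate; then N-formylsaccharin, THF, rt
Reagents that add atoms: N-formylsaccharin, O=CN1C(=O)c2ccccc2S1(=O)=O
Why: A 2,4-dinitrobenzenesulfonamide is cleaved by a primary amine through ipso substitution (Meisenheimer complex) with loss of SO2, which avoids thiolate and so spares the enone, and N-formylsaccharin formylates the freed secondary amine at room temperature without disturbing the acetates.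

**Compound list**

1 | 3-methylcyclohex-2-en-1-one | CC1=CC(=O)CCC1 | starting material
2 | (R)-3-methyl-3-(4,4,5,5-tetramethyl-1,3,2-dioxaborolan-2-yl)cyclohexan-1-one (not isolated) | O=C1C[C@@](C)(B2OC(C)(C)C(C)(C)O2)CCC1 | intermediate
3 | (S)-3-hydroxy-3-methylcyclohexan-1-one | O=C1C[C@@](C)(O)CCC1 | intermediate
4 | (S)-trimethyl{[5-methyl-5-(trimethylsilyloxy)cyclohex-1-en-1-yl]oxy}silane (not isolated) | C[Si](C)(C)OC1=CCC[C@](C)(O[Si](C)(C)C)C1 | intermediate
5 | (S)-5-methyl-5-(trimethylsilyloxy)cyclohex-2-en-1-one | O=C1C[C@@](C)(O[Si](C)(C)C)CC=C1 | intermediate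
6 | (S)-2-iodo-5-methyl-5-(trimethylsilyloxy)cyclohex-2-en-1-one | O=C1C[C@@](C)(O[Si](C)(C)C)CC=C1I | intermediate
7 | (allyloxy)(tert-butyl)dimethylsilane | C=CCO[Si](C)(C)C(C)(C)C | starting material
8 | 9-[3-(tert-butyldimethylsilyloxy)propyl]-9-borabicyclo[3.3.1]nonane (not isolated) | CC(C)(C)[Si](C)(C)OCCCB1C2CCCC1CCC2 | intermediate
9 | (S)-2-[3-(tert-butyldimethylsilyloxy)propyl]-5-methyl-5-(trimethylsilyloxy)cyclohex-2-en-1-one | O=C1C[C@@](C)(O[Si](C)(C)C)CC=C1CCCO[Si](C)(C)C(C)(C)C | intermediate
10 | propa-1,2-diene (allene) | C=C=C | starting material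
11 | (1S,4S,6R)-1-[3-(tert-butyldimethylsilyloxy)propyl]-4-methyl-8-methylidene-4-(trimethylsilyloxy)bicyclo[4.2.0]octan-2-one | O=C1C[C@@](C)(O[Si](C)(C)C)C[C@H]2CC(=C)[C@]21CCCO[Si](C)(C)C(C)(C)C | intermediate
12 | (1S,2S,4S,6R)-1-[3-(tert-butyldimethylsilyloxy)propyl]-4-methyl-8-methylidene-4-(trimethylsilyloxy)bicyclo[4.2.0]octan-2-ol (not isolated) | O[C@H]1C[C@@](C)(O[Si](C)(C)C)C[C@H]2CC(=C)[C@]21CCCO[Si](C)(C)C(C)(C)C | intermediate
13 | (1S,2S,4S,6R)-1-[3-(tert-butyldimethylsilyloxy)propyl]-4-methyl-8-methylidenebicyclo[4.2.0]octane-2,4-diol | O[C@H]1C[C@@](C)(O)C[C@H]2CC(=C)[C@]21CCCO[Si](C)(C)C(C)(C)C | intermediate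
14 | (1S,2S,4S,6R)-1-[3-(tert-butyldimethylsilyloxy)propyl]-4-methyl-8-methylidenebicyclo[4.2.0]octane-2,4-diyl diacetate | CC(=O)O[C@H]1C[C@@](C)(OC(C)=O)C[C@H]2CC(=C)[C@]21CCCO[Si](C)(C)C(C)(C)C | intermediate
15 | (1R,2S,4S,6S)-1-[3-(tert-butyldimethylsilyloxy)propyl]-4-methyl-8-oxobicyclo[4.2.0]octane-2,4-diyl diacetate | CC(=O)O[C@H]1C[C@@](C)(OC(C)=O)C[C@H]2CC(=O)[C@]21CCCO[Si](C)(C)C(C)(C)C | intermediate
16 | (but-3-yn-1-yloxy)(tert-butyl)dimethylsilane | C#CCCO[Si](C)(C)C(C)(C)C | starting material
17 | lithium 4-(tert-butyldimethylsilyloxy)but-1-yn-1-ide (not isolated) | [Li]C#CCCO[Si](C)(C)C(C)(C)C | intermediate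
18 | (1R,2S,4S,6R,8S)-1-[3-(tert-butyldimethylsilyloxy)propyl]-8-[4-(tert-butyldimethylsilyloxy)but-1-yn-1-yl]-8-hydroxy-4-methylbicyclo[4.2.0]octane-2,4-diyl diacetate | CC(=O)O[C@H]1C[C@@](C)(OC(C)=O)C[C@H]2C[C@](O)(C#CCCO[Si](C)(C)C(C)(C)C)[C@]21CCCO[Si](C)(C)C(C)(C)C | intermediate
19 | (1E,3aS,5S,7S,7aS)-7a-[3-(tert-butyldimethylsilyloxy)propyl]-1-[3-(tert-butyldimethylsilyloxy)propylidene]-5-methyl-2-oxooctahydro-1H-indene-5,7-diyl diacetate | CC(=O)O[C@H]1C[C@@](C)(OC(C)=O)C[C@H]2CC(=O)/C(=C/CCO[Si](C)(C)C(C)(C)C)[C@]21CCCO[Si](C)(C)C(C)(C)C | intermediate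
20 | (1E,3aS,5S,7S,7aS)-7a-(3-hydroxypropyl)-1-(3-hydroxypropylidene)-5-methyl-2-oxooctahydro-1H-indene-5,7-diyl diacetate | CC(=O)O[C@H]1C[C@@](C)(OC(C)=O)C[C@H]2CC(=O)/C(=C/CCO)[C@]21CCCO | intermediate
21 | 2,4-dinitrobenzenesulfonamide | NS(=O)(=O)c1ccc(cc1[N+](=O)[O-])[N+](=O)[O-] | starting material
22 | (1E,3aS,5S,7S,7aS)-7a-{3-[(2,4-dinitrophenyl)sulfonylamino]propyl}-1-(3-hydroxypropylidene)-5-methyl-2-oxooctahydro-1H-indene-5,7-diyl diacetate (not isolated) | CC(=O)O[C@H]1C[C@@](C)(OC(C)=O)C[C@H]2CC(=O)/C(=C/CCO)[C@]21CCCNS(=O)(=O)c3ccc(cc3[N+](=O)[O-])[N+](=O)[O-] | intermediate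
23 | N-(2,4-dinitrophenylsulfonyl) azonine (3E,7S,12S,13S,15S)-13β,15β-diacetate 5-ketone (tricyclic; 16α-methyl) | CC(=O)O[C@H]1C[C@@](C)(OC(C)=O)C[C@H]2CC(=O)/C3=C/CCN(S(=O)(=O)c4ccc(cc4[N+](=O)[O-])[N+](=O)[O-])CCC[C@@]321 | intermediate
24 | N-unsubstituted azonine (3E,7S,12S,13S,15S)-13β,15β-diacetate 5-ketone (not isolated) | CC(=O)O[C@H]1C[C@@](C)(OC(C)=O)C[C@H]2CC(=O)/C3=C/CCNCCC[C@@]321 | intermediate
25 | CNP0137427.1, N-formyl azonine (3E,7S,12S,13S,15S)-13β,15β-diacetate 5-ketone (all four stereocentres S; E enone) | CC(=O)O[C@H]1C[C@@](C)(OC(C)=O)C[C@H]2CC(=O)/C3=C/CCN(C=O)CCC[C@@]321 | target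

**Totals**

Total step count: 13. Longest linear sequence: 13 steps (1 to 25).

**Steps most likely to fail**

Step 10 (the step labelled as a proposed new method). The 1,2-shift onto an alkyl-substituted internal alkyne may be slower than Meyer–Schuster rearrangement or hydration of the gold-activated alkyne. The fallback uses known chemistry only and sets out from 15. Addition of HC≡CMgBr (THF, −78 °C) would give the ethynyl carbinol F1. The same cationic gold catalyst would then effect the terminal-alkyne ring expansion that is established for ethynylcyclobutanols and give the 2-methylidene cis-hydrindanone F2. HF·pyridine would free the primary alcohol F3. Mitsunobu alkylation (PPh3, DIAD) of N-(but-3-en-1-yl)-2,4-dinitrobenzenesulfonamide F4 (from but-3-en-1-amine, 2,4-dinitrobenzenesulfonyl chloride and Et3N) with F3 would give the diene sulfonamide F5. Ring-closing metathesis with the second-generation Hoveyda–Grubbs catalyst (H2IMes)Cl2Ru=CH(2-i-PrOC6H4) in hot toluene at high dilution would close the nine-membered ring. In that ring the new trisubstituted C3=C4 bond can only be cis within the ring, which is the E enone, and the fallback comes back to the route at 23.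

Step 12. Intermolecular oligomerisation or twofold sulfonamidation may outrun closure of the nine-membered ring. The fallback sets out from 15 and differentiates the two chain ends. The lithium acetylide of (but-3-yn-1-yloxy)triisopropylsilane would give the carbinol F6 and, by the ring expansion of step 10, the enone with two different silyl ethers F7. Buffered HF·pyridine at 0 °C would cleave only the primary tert-butyldimethylsilyl ether and give the C9 alcohol F8. Mitsunobu reaction with an excess of 21 would give the mono-alkylated sulfonamide F9. HF·pyridine at rt would then remove the triisopropylsilyl group and come back to the route at 22, now isolated, which a separate, purely intramolecular Fukuyama–Mitsunobu closure at high dilution would take to 23.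

Step 6. Incomplete thermodynamic control, or reductive cleavage next to the four-membered ring, could erode the C13 configuration. The fallback sets out from 11. Methanolysis (K2CO3, MeOH) would give the β-hydroxy ketone F10. A chelation-controlled syn-1,3-reduction (Et2BOMe, NaBH4, THF/MeOH, −78 °C; Narasaka–Prasad conditions), in which external hydride attacks the carbonyl face opposite the boron bridge between the C15 and C13 oxygens, would give the cis-diol and come back to the route at 13.

**Further compounds**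

F1 | step 10 | (1R,2S,4S,6R,8S)-1-[3-(tert-butyldimethylsilyloxy)propyl]-8-ethynyl-8-hydroxy-4-methylbicyclo[4.2.0]octane-2,4-diyl diacetate | CC(=O)O[C@H]1C[C@@](C)(OC(C)=O)C[C@H]2C[C@](O)(C#C)[C@]21CCCO[Si](C)(C)C(C)(C)C
F2 | step 10 | (3aS,5S,7S,7aS)-7a-[3-(tert-butyldimethylsilyloxy)propyl]-5-methyl-1-methylidene-2-oxooctahydro-1H-indene-5,7-diyl diacetate | CC(=O)O[C@H]1C[C@@](C)(OC(C)=O)C[C@H]2CC(=O)C(=C)[C@]21CCCO[Si](C)(C)C(C)(C)C
F3 | step 10 | (3aS,5S,7S,7aS)-7a-(3-hydroxypropyl)-5-methyl-1-methylidene-2-oxooctahydro-1H-indene-5,7-diyl diacetate | CC(=O)O[C@H]1C[C@@](C)(OC(C)=O)C[C@H]2CC(=O)C(=C)[C@]21CCCO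
F4 | step 10 | N-(but-3-en-1-yl)-2,4-dinitrobenzenesulfonamide | C=CCCNS(=O)(=O)c1ccc(cc1[N+](=O)[O-])[N+](=O)[O-]
F5 | step 10 | (3aS,5S,7S,7aS)-7a-{3-[(but-3-en-1-yl)(2,4-dinitrophenylsulfonyl)amino]propyl}-5-methyl-1-methylidene-2-oxooctahydro-1H-indene-5,7-diyl diacetate | CC(=O)O[C@H]1C[C@@](C)(OC(C)=O)C[C@H]2CC(=O)C(=C)[C@]21CCCN(CCC=C)S(=O)(=O)c3ccc(cc3[N+](=O)[O-])[N+](=O)[O-]
F6 | step 12 | (1R,2S,4S,6R,8S)-1-[3-(tert-butyldimethylsilyloxy)propyl]-8-hydroxy-4-methyl-8-[4-(triisopropylsilyloxy)but-1-yn-1-yl]bicyclo[4.2.0]octane-2,4-diyl diacetate | CC(=O)O[C@H]1C[C@@](C)(OC(C)=O)C[C@H]2C[C@](O)(C#CCCO[Si](C(C)C)(C(C)C)C(C)C)[C@]21CCCO[Si](C)(C)C(C)(C)C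
F7 | step 12 | (1E,3aS,5S,7S,7aS)-7a-[3-(tert-butyldimethylsilyloxy)propyl]-5-methyl-2-oxo-1-[3-(triisopropylsilyloxy)propylidene]octahydro-1H-indene-5,7-diyl diacetate | CC(=O)O[C@H]1C[C@@](C)(OC(C)=O)C[C@H]2CC(=O)/C(=C/CCO[Si](C(C)C)(C(C)C)C(C)C)[C@]21CCCO[Si](C)(C)C(C)(C)C
F8 | step 12 | (1E,3aS,5S,7S,7aS)-7a-(3-hydroxypropyl)-5-methyl-2-oxo-1-[3-(triisopropylsilyloxy)propylidene]octahydro-1H-indene-5,7-diyl diacetate | CC(=O)O[C@H]1C[C@@](C)(OC(C)=O)C[C@H]2CC(=O)/C(=C/CCO[Si](C(C)C)(C(C)C)C(C)C)[C@]21CCCO
F9 | step 12 | (1E,3aS,5S,7S,7aS)-7a-{3-[(2,4-dinitrophenyl)sulfonylamino]propyl}-5-methyl-2-oxo-1-[3-(triisopropylsilyloxy)propylidene]octahydro-1H-indene-5,7-diyl diacetate | CC(=O)O[C@H]1C[C@@](C)(OC(C)=O)C[C@H]2CC(=O)/C(=C/CCO[Si](C(C)C)(C(C)C)C(C)C)[C@]21CCCNS(=O)(=O)c3ccc(cc3[N+](=O)[O-])[N+](=O)[O-]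
F10 | step 6 | (1S,4S,6R)-1-[3-(tert-butyldimethylsilyloxy)propyl]-4-hydroxy-4-methyl-8-methylidenebicyclo[4.2.0]octan-2-one | O=C1C[C@@](C)(O)C[C@H]2CC(=C)[C@]21CCCO[Si](C)(C)C(C)(C)C
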